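# Proposed total synthesis of CNP0191628.1 (compound 26)

## Analysis of the target

Target 26 is a germacranolide. Its ten-membered carbocycle is numbered C1–C10: C1 is the carbinol carbon, C4/C5 are the epoxide carbons, C6 carries the angelate, C7/C8 are the ring-fusion carbons and C9=C10 is the ring alkene, with methyl C14 on C10 and methyl C15 on C4. The carbocycle is trans-fused at C7–C8 to an α-methylene-γ-butyrolactone (O–C8–C7–C11–C12, exocyclic C13).

The ring holds two Z-configured trisubstituted olefin units in a 1,6-relationship, one as the free alkene C9=C10 and one as the cis-epoxide C4–C5, so the usual E,E-germacradiene logic does not apply.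

There are six stereocentres: C1 (R), C4 (R), C5 (S), C6 (S), C7 (R) and C8 (S). C4 to C8 are contiguous: H7 and H8 are anti, O6 is anti to C8 along the C5–C6–C7–C11 backbone, and the epoxide oxygen lies on the same ring face as O6. C1 is related to C8 only across the Z alkene, with the two oxygens on opposite faces.

The feature that invites the plan is the C6–C7–C8 triad. C7 is the only ring carbon with a carbon branch (C11). Both of its ring neighbours are secondary allylic carbinol carbons, each joined to a (Z)-CH=C(CH3)–CH2 arm (C5=C4–C3 and C9=C10–C1). The ring is therefore pseudo-symmetric about C7, and O6 and O8 differ only in their acyl partner (angelate versus lactone).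

Sensitive groups are the exo-methylene lactone (Michael acceptor, base), the angelate (isomerises to the tiglate), the trisubstituted epoxide next to an acyloxy carbon (acid), the allylic C1 alcohol, and the Z-enal and allylic halide intermediates needed for any C–C closure at C6 or C8. The lactone can in principle migrate from O8 to O6.

The synthesis is hard because a ten-membered ring must be closed while two Z trisubstituted olefins are kept, five contiguous stereocentres are set, and O6 and O8 are told apart.

## Retrosynthetic reasoning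

**End game (26 ⇐ 25 ⇐ 22 + 23 ⇐ 21).** The Si–O bond at O1, the O6–acyl bond and the two C–O bonds of the epoxide are cut last. The epoxide oxygen is syn to O6 on a cyclic (Z)-allylic alcohol, which is what a hydroxyl-directed, vanadium-catalysed epoxidation of a medium-ring cis-allylic alcohol delivers. The epoxide is therefore put in after ring closure, directed by a free O6, and O6 is acylated only afterwards with 23. O1 must stay capped so that it cannot direct oxidation of C9=C10. This reduces C4 and C5 to one requirement: macrocycle 21 with O6 free and O1 silylated.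

**Key disconnection (21 ⇐ 19), C6–C7.** Cutting here opens the ten-membered ring and removes the stereocentres C6 and C7 together. The lactone stays closed on O8, so the O6/O8 problem is already decided in the precursor. The forward reaction produces exactly the free C6 hydroxyl that the end game needs. It must generate a nucleophile at C13 of the butenolide in 19 and add it through C7 to the C6 aldehyde, on the face of C7 away from the C8–C9 bond and with an anti C6/C7 relationship. The precursor 19 is acyclic apart from the butenolide and has two stereocentres, against four in the bicyclic 21.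

**Adjustment at C6 (19 ⇐ 18 ⇐ 17).** The C6 aldehyde is carried as a PMB ether, so that only one aldehyde (C8) is present when C7 is first introduced.

**Second bond to C7 (17 ⇐ 13 + 3), C7–C8 and O8–C12.** The same carbon, C7, is used as a nucleophile a second time. Compound 3 is a four-carbon C7/C11/C12/C13 unit that can be allylated twice, because the first allylation leaves a new allylic bromide at C7. Both ring bonds to C7 thus come from one reaction type and one reagent. Cutting C7–C8 at this point means the lactone forms at O8 before C6 is even an electrophile. The forward step must set C8 by reagent control, since C1 is too remote to be trusted.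

**Z-alkene C9=C10 and C1 (13 ⇐ 12 ⇐ 11 ⇐ 10 ⇐ 9 ⇐ 7 + 8).** The C10–C14 bond is cut (syn delivery of methyl to an ynoate fixes the Z geometry), then the C1–C10 bond (enantioselective alkynylation of aldehyde 7 by 8 sets C1). The ester of 8 becomes C8.

**C1–C6 arm (7 ⇐ 5 ⇐ 4).** Carbons C1–C6 with the (Z)-C4=C5 alkene, C15 and O6 are the neryl skeleton of 4 minus its isopropylidene end, which is excised by epoxidation and glycol cleavage.

**C7 reagent (3 ⇐ 2 ⇐ 1).** Bromination and dehydrobromination of the commercial acrylate 1.

## Alternatives that were turned down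

**Alternative 1:** the textbook ring closure, cutting the ring alkene C9=C10. The forward key step would be ring-closing metathesis of the acyclic diene A1 (vinyl on C8, 2-propenyl on C1) with a second-generation Grubbs catalyst.
- It asks metathesis to make a Z trisubstituted olefin flanked by two oxygenated stereocentres inside a ten-membered ring. There the reaction is reversible, oligomerisation competes, and nothing in A1 enforces the Z geometry.
- A1 already contains two further alkenes that can enter metathesis (C11=C13 and the angelate).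
- All six stereocentres, the epoxide and the lactone would have to be made on an open chain, without any help from the ring, and the key step then only closes a bond.

**Alternative 2:** the established germacranolide closure, cutting C7–C8 and forming the lactone after the C–C bond. The forward key step would treat the acyclic (Z)-2-(bromomethyl)enoate aldehyde A2 with divalent chromium and let the new O8 alkoxide lactonise.
- O6 must be protected through the closure and deprotected afterwards, and A2 needs a 2-(bromomethyl)enoate built next to the C6 stereocentre, which costs more steps than it saves.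
- The acyclic allylchromium equilibrates between its geometric isomers, so the C7/C8 relationship is left to the ring conformation.
- After deprotection, O6 and O8 are both γ to C12, so lactone migration is invited just when O6 has to be used.
- Closing through the preformed lactone at C6–C7 (the route chosen) removes all three problems.

**Alternative 3:** ring contraction, cutting C7–C8 as a [2,3]-Wittig rearrangement of the thirteen-membered diallyl ether A3 (O bridging C8 and C13; deprotonation at C8).
- A thirteen-membered ether is easier to close than the carbocycle, and the rearrangement would set C7 and C8 together.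
- However, the two ether α-positions (C8 and C13) are both allylic CH2 groups of similar acidity, so the site of deprotonation is not secure.
- The allyl anion at C8 can lose the Z geometry of C9=C10.
- A strong base has to be used next to two silyl ethers.
- The product would still need C12 oxidised and lactonised and O6 deprotected, about five extra steps.

Key step: step 13

Assumption: the chiral ligand of step 5 is written as one antipode; the sense of induction follows the accepted transition-state models, and the other antipode is used if it proves opposite. In step 10, the ligand antipode that gives the drawn product is meant.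

## Route

Step 1
Reactants: 1 methyl 2-(bromomethyl)prop-2-enoate
Product: 2 methyl 2,3-dibromo-2-(bromomethyl)propanoate
Conditions: Br2, CH2Cl2, 0 °C to rt
Reagents that add atoms: bromine, BrBr
Why: Electrophilic bromination of the acrylate double bond; the new quaternary carbon carries two identical CH2Br groups and is not a stereocentre.

Step 2
Reactants: 2 methyl 2,3-dibromo-2-(bromomethyl)propanoate
Product: 3 methyl 3-bromo-2-(bromomethyl)prop-2-enoate (mixture of geometric isomers)
Conditions: i-Pr2NEt (1.05 equiv), CH2Cl2, 0 °C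
Reagents that add atoms: none
Why: Dehydrobromination (E2) can only take a CH2Br proton together with the tertiary α-bromine and so gives the conjugated vinyl bromide; both geometric isomers are usable because the allylchromium made from them in step 10 equilibrates.

Step 3
Reactants: 4 nerol
Product: 5 1-({[(2Z)-3,7-dimethylocta-2,6-dien-1-yl]oxy}methyl)-4-methoxybenzene (neryl PMB ether)
Conditions: NaH, 4-methoxybenzyl chloride, Bu4NI (cat.), THF/DMF, 0 °C to rt
Reagents that add atoms: 4-methoxybenzyl chloride, COc1ccc(CCl)cc1
Why: Williamson ether synthesis; the PMB ether masks O6 through the hydride, cuprate and first chromium steps and is later removed under neutral oxidative conditions that spare the silyl ether.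

Step 4
Reactants: 5 neryl PMB ether
Product: 7 (4Z)-6-[(4-methoxyphenyl)methoxy]-4-methylhex-4-enal, via epoxide 6 (not isolated)
Conditions: mCPBA, NaHCO3, CH2Cl2, −20 °C; then H5IO6, THF/H2O, 0 °C
Reagents that add atoms: 3-chloroperoxybenzoic acid, OOC(=O)c1cccc(Cl)c1
Why: Prilezhaev epoxidation should pick the remote, more electron-rich trisubstituted alkene (the C4=C5 alkene is deactivated by the allylic ether oxygen); periodic acid then opens the epoxide and cleaves the glycol, excising acetone and leaving the Z alkene untouched.

Step 5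
Reactants: 7 (4Z)-6-[(4-methoxyphenyl)methoxy]-4-methylhex-4-enal; 8 methyl propiolate
Product: 9 methyl (4R,7Z)-4-hydroxy-9-[(4-methoxyphenyl)methoxy]-7-methylnon-7-en-2-ynoate
Conditions: Me2Zn, (S,S)-ProPhenol (20 mol %), Ph3PO (40 mol %), toluene, 0 °C
Reagents that add atoms: none
Why: Catalytic enantioselective alkynylation of an aldehyde by an alkynylzinc under dinuclear zinc–ProPhenol catalysis; the catalyst pocket selects the aldehyde face and sets C1 (R), the first stereocentre of the route.

Step 6
Reactants: 9 methyl (4R,7Z)-4-hydroxy-9-[(4-methoxyphenyl)methoxy]-7-methylnon-7-en-2-ynoate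
Product: 10 methyl (4R,7Z)-4-[(tert-butyldimethylsilyl)oxy]-9-[(4-methoxyphenyl)methoxy]-7-methylnon-7-en-2-ynoate
Conditions: TBSCl, imidazole, DMF, rt
Reagents that add atoms: tert-butyldimethylsilyl chloride, CC(C)(C)[Si](C)(C)Cl
Why: Standard silylation of a secondary propargylic alcohol; the silyl ether prevents butenolide formation after step 7 and later keeps O1 from directing the epoxidation.

Step 7
Reactants: 10 methyl (4R,7Z)-4-[(tert-butyldimethylsilyl)oxy]-9-[(4-methoxyphenyl)methoxy]-7-methylnon-7-en-2-ynoate
Product: 11 methyl (2Z,4R,7Z)-4-[(tert-butyldimethylsilyl)oxy]-9-[(4-methoxyphenyl)methoxy]-3,7-dimethylnona-2,7-dienoate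
Conditions: Me2CuLi, THF, −78 °C; MeOH quench at −78 °C
Reagents that add atoms: lithium dimethylcuprate, [Li+].C[Cu-]C
Why: Conjugate addition of a dialkylcuprate to an ynoate is a syn carbocupration; protonation of the alkenylcuprate at −78 °C with retention puts C14 cis to H9 and therefore C1 cis to the ester carbon C8, which is the (Z)-C9=C10 alkene of the target.

Step 8
Reactants: 11 methyl (2Z,4R,7Z)-4-[(tert-butyldimethylsilyl)oxy]-9-[(4-methoxyphenyl)methoxy]-3,7-dimethylnona-2,7-dienoate
Product: 12 (2Z,4R,7Z)-4-[(tert-butyldimethylsilyl)oxy]-9-[(4-methoxyphenyl)methoxy]-3,7-dimethylnona-2,7-dien-1-ol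
Conditions: i-Bu2AlH (2.2 equiv), CH2Cl2, −78 °C; Rochelle salt work-up
Reagents that add atoms: none
Why: 1,2-Reduction of the enoate by the aluminium hydride at low temperature gives the (Z)-allylic alcohol without touching the silyl and PMB ethers.

Step 9
Reactants: 12 (2Z,4R,7Z)-4-[(tert-butyldimethylsilyl)oxy]-9-[(4-methoxyphenyl)methoxy]-3,7-dimethylnona-2,7-dien-1-ol
Product: 13 (2Z,4R,7Z)-4-[(tert-butyldimethylsilyl)oxy]-9-[(4-methoxyphenyl)methoxy]-3,7-dimethylnona-2,7-dienal
Conditions: MnO2, CH2Cl2, rt
Reagents that add atoms: none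
Why: MnO2 oxidises the primary allylic alcohol selectively and under neutral conditions, which should keep the Z geometry of the enal.

Step 10
Reactants: 13 (2Z,4R,7Z)-4-[(tert-butyldimethylsilyl)oxy]-9-[(4-methoxyphenyl)methoxy]-3,7-dimethylnona-2,7-dienal; 3 methyl 3-bromo-2-(bromomethyl)prop-2-enoate
Product: 17 (5S)-3-(bromomethyl)-5-[(1Z,3R,6Z)-3-[(tert-butyldimethylsilyl)oxy]-8-[(4-methoxyphenyl)methoxy]-2,6-dimethylocta-1,6-dien-1-yl]furan-2(5H)-one, via allylchromium 14 (not isolated), via chromium alkoxide 15 (not isolated), via bromolactone 16 (not isolated)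
Conditions: CrCl2 (2.0 equiv), N-[2-(4-isopropyl-4,5-dihydro-1,3-oxazol-2-yl)-6-methylphenyl]methanesulfonamide (2.2 equiv, enantiomer chosen for the C8 configuration of 17), Et3N (2.2 equiv), THF, rt; then 3 (1.3 equiv) and 13, 0 °C to rt; then LiBr (5 equiv), rt
Reagents that add atoms: lithium bromide, [Li+].[Br-]
Why: Barbier-type Nozaki–Hiyama–Kishi allylation: divalent chromium inserts into the allylic C–Br bond of 3 to give 14, which adds through its bromine-bearing γ-carbon (C7) to the aldehyde in a closed chair transition state whose facial sense is set by the chiral ligand on chromium (C8, S). The alkoxide 15 closes the γ-lactone 16, and bromide-induced allylic transposition (SN2') converts both C7 epimers of 16 into the single conjugated primary bromide 17. CrCl2 is kept limiting against the excess of 3 so that the new secondary allylic bromide is not reduced further.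

Step 11
Reactants: 17 (5S)-3-(bromomethyl)-5-[(1Z,3R,6Z)-3-[(tert-butyldimethylsilyl)oxy]-8-[(4-methoxyphenyl)methoxy]-2,6-dimethylocta-1,6-dien-1-yl]furan-2(5H)-one
Product: 18 (5S)-3-(bromomethyl)-5-[(1Z,3R,6Z)-3-[(tert-butyldimethylsilyl)oxy]-8-hydroxy-2,6-dimethylocta-1,6-dien-1-yl]furan-2(5H)-one
Conditions: DDQ (1.3 equiv), CH2Cl2/pH 7 buffer, 0 °C
Reagents that add atoms: none
Why: Oxidative PMB cleavage (hydride abstraction at the benzylic carbon, hydrolysis of the oxocarbenium ion) is neutral and should leave the allylic bromide, the butenolide and the silyl ether intact.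

Step 12
Reactants: 18 (5S)-3-(bromomethyl)-5-[(1Z,3R,6Z)-3-[(tert-butyldimethylsilyl)oxy]-8-hydroxy-2,6-dimethylocta-1,6-dien-1-yl]furan-2(5H)-one
Product: 19 (2Z,6R,7Z)-8-[(2S)-4-(bromomethyl)-5-oxo-2,5-dihydrofuran-2-yl]-6-[(tert-butyldimethylsilyl)oxy]-3,7-dimethylocta-2,7-dienal
Conditions: MnO2, CH2Cl2, rt
Reagents that add atoms: none
Why: Allylic oxidation with MnO2 as in step 9; the conditions are neutral, so the allylic bromide, the epimerisable C8 centre and the Z geometry of the new enal should survive.

Step 13
Reactants: 19 (2Z,6R,7Z)-8-[(2S)-4-(bromomethyl)-5-oxo-2,5-dihydrofuran-2-yl]-6-[(tert-butyldimethylsilyl)oxy]-3,7-dimethylocta-2,7-dienal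
Product: 21 (1R,4Z,6R,7S,8S,9Z)-1-[(tert-butyldimethylsilyl)oxy]-6-hydroxygermacra-4,9,11(13)-trien-12,8-olide, via allylchromium 20 (not isolated)
Conditions: CrCl2 (8 equiv), THF, rt, slow addition of 19 (final 0.002 M); aq. NH4Cl
Reagents that add atoms: none
Why: Two equivalents of divalent chromium reduce the C13–Br bond of 19 to the allylchromium 20, which adds through its γ-carbon C7 to the C6 aldehyde in a closed six-membered chair transition state (Cr, O6, C6, C7, C11, C13) and moves the double bond from C7=C11 to C11=C13. The closest known reaction types are the intramolecular Nozaki–Hiyama–Kishi allylation of 2-(alkoxycarbonyl)allyl bromides used to close ten-membered germacranolide rings, and the intermolecular Barbier allylation of aldehydes by 3-(bromomethyl)butenolides. The ten-membered carbocycle is closed by C6–C7 bond formation in an exo-trig mode (the carbonyl oxygen stays outside the ring and becomes the C6 hydroxyl); the lactone ring is not formed here but is converted from the butenolide into the α-methylene lactone. C7 is controlled by C8: the new bond should form on the face of the flat butenolide opposite to the C8–C9 bond, because bonding on the same face would eclipse the forming C6–C7 bond with C8–C9, and this gives the trans ring fusion. C6 is controlled by the locked geometry of the allyl unit: in the butenolide, C8 is held trans to C13 across C7=C11 (an E-type γ-substituted allylmetal that cannot isomerise), so the chair with the aldehyde substituent C5 equatorial gives the anti relationship of O6 and C8, which is the 6R,7S arrangement of 21. Three selectivities are needed: ring closure over oligomerisation (high dilution, slow addition), attack on the aldehyde only (O1 is silylated, no other carbonyl electrophile is within reach and the lactone carbonyl is inert to allylchromium reagents), and retention of C8 and of both Z alkenes (neutral, non-basic medium). The product emerges with O6 free and O8 already locked in the lactone.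

Step 14
Reactants: 21 (1R,4Z,6R,7S,8S,9Z)-1-[(tert-butyldimethylsilyl)oxy]-6-hydroxygermacra-4,9,11(13)-trien-12,8-olide
Product: 22 (1R,4R,5S,6S,7S,8S,9Z)-1-[(tert-butyldimethylsilyl)oxy]-4,5-epoxy-6-hydroxygermacra-9,11(13)-dien-12,8-olide
Conditions: VO(acac)2 (5 mol %), t-BuOOH, CH2Cl2, 0 °C
Reagents that add atoms: tert-butyl hydroperoxide, CC(C)(C)OO
Why: Hydroxyl-directed epoxidation: the vanadium alkoxide of O6 delivers the peroxide oxygen to C4=C5 on the face syn to O6, which for a (Z)-allylic alcohol held in a medium ring gives the cis epoxy alcohol (C4 R, C5 S). C11=C13 is electron-poor and C9=C10 has no free hydroxyl next to it, so neither should react.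

Step 15
Reactants: 22 (1R,4R,5S,6S,7S,8S,9Z)-1-[(tert-butyldimethylsilyl)oxy]-4,5-epoxy-6-hydroxygermacra-9,11(13)-dien-12,8-olide; 23 angelic acid
Product: 25 (1R,4R,5S,6S,7R,8S,9Z)-6-angeloyloxy-1-[(tert-butyldimethylsilyl)oxy]-4,5-epoxygermacra-9,11(13)-dien-12,8-olide, via mixed anhydride 24 (not isolated)
Conditions: 2,4,6-trichlorobenzoyl chloride, Et3N, toluene, rt; then 22, 60 °C
Reagents that add atoms: none
Why: Yamaguchi esterification through the mixed anhydride 24, run without a nucleophilic amine catalyst so that the (Z)-2-methylbut-2-enoyl group is transferred without isomerisation to the tiglate; no stereocentre is touched.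

Step 16
Reactants: 25 (1R,4R,5S,6S,7R,8S,9Z)-6-angeloyloxy-1-[(tert-butyldimethylsilyl)oxy]-4,5-epoxygermacra-9,11(13)-dien-12,8-olide
Product: 26 (1R,4R,5S,6S,7R,8S,9Z)-6-angeloyloxy-4,5-epoxy-1-hydroxygermacra-9,11(13)-dien-12,8-olide (CNP0191628.1)
Conditions: HF·pyridine, pyridine, THF, 0 °C to rt
Reagents that add atoms: none
Why: Fluoride-mediated cleavage of the silyl ether under buffered conditions that should tolerate the epoxide, the angelate and the α-methylene lactone; it frees the C1 hydroxyl and completes the target.

## Compound list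

1 | methyl 2-(bromomethyl)prop-2-enoate | C=C(CBr)C(=O)OC | starting material
2 | methyl 2,3-dibromo-2-(bromomethyl)propanoate | COC(=O)C(Br)(CBr)CBr | intermediate
3 | methyl 3-bromo-2-(bromomethyl)prop-2-enoate (mixture of geometric isomers) | COC(=O)C(CBr)=CBr | intermediate
4 | nerol, (2Z)-3,7-dimethylocta-2,6-dien-1-ol | CC(C)=CCC/C(C)=C\CO | starting material
5 | 1-({[(2Z)-3,7-dimethylocta-2,6-dien-1-yl]oxy}methyl)-4-methoxybenzene | CC(C)=CCC/C(C)=C\COCc1ccc(OC)cc1 | intermediate
6 | 2-{(3Z)-5-[(4-methoxyphenyl)methoxy]-3-methylpent-3-en-1-yl}-3,3-dimethyloxirane (racemic at the oxirane CH) | CC1(C)OC1CC/C(C)=C\COCc1ccc(OC)cc1 | intermediate (not isolated)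
7 | (4Z)-6-[(4-methoxyphenyl)methoxy]-4-methylhex-4-enal | O=CCC/C(C)=C\COCc1ccc(OC)cc1 | intermediate
8 | methyl propiolate | C#CC(=O)OC | starting material
9 | methyl (4R,7Z)-4-hydroxy-9-[(4-methoxyphenyl)methoxy]-7-methylnon-7-en-2-ynoate | COC(=O)C#C[C@H](O)CC/C(C)=C\COCc1ccc(OC)cc1 | intermediate
10 | methyl (4R,7Z)-4-[(tert-butyldimethylsilyl)oxy]-9-[(4-methoxyphenyl)methoxy]-7-methylnon-7-en-2-ynoate | COC(=O)C#C[C@H](O[Si](C)(C)C(C)(C)C)CC/C(C)=C\COCc1ccc(OC)cc1 | intermediate
11 | methyl (2Z,4R,7Z)-4-[(tert-butyldimethylsilyl)oxy]-9-[(4-methoxyphenyl)methoxy]-3,7-dimethylnona-2,7-dienoate | COC(=O)/C=C(/C)[C@H](O[Si](C)(C)C(C)(C)C)CC/C(C)=C\COCc1ccc(OC)cc1 | intermediate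
12 | (2Z,4R,7Z)-4-[(tert-butyldimethylsilyl)oxy]-9-[(4-methoxyphenyl)methoxy]-3,7-dimethylnona-2,7-dien-1-ol | OC/C=C(/C)[C@H](O[Si](C)(C)C(C)(C)C)CC/C(C)=C\COCc1ccc(OC)cc1 | intermediate
13 | (2Z,4R,7Z)-4-[(tert-butyldimethylsilyl)oxy]-9-[(4-methoxyphenyl)methoxy]-3,7-dimethylnona-2,7-dienal | O=C/C=C(/C)[C@H](O[Si](C)(C)C(C)(C)C)CC/C(C)=C\COCc1ccc(OC)cc1 | intermediate
14 | allylchromium from 3: chloro(sulfonamidato ligand)[3-bromo-2-(methoxycarbonyl)prop-2-en-1-yl]chromium (ligand configuration not encoded in the SMILES of 14 and 15) | COC(=O)C(=CBr)C[Cr](Cl)N(c1c(C)cccc1C1=NC(C(C)C)CO1)S(C)(=O)=O | intermediate (not isolated)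
15 | chromium alkoxide of methyl (4S)-3-bromo-4-hydroxy-2-methylidene ester adduct of 13 (C3 epimers, C8 = S) | COC(=O)C(=C)C(Br)[C@@H](O[Cr](Cl)N(c1c(C)cccc1C1=NC(C(C)C)CO1)S(C)(=O)=O)/C=C(/C)[C@H](O[Si](C)(C)C(C)(C)C)CC/C(C)=C\COCc1ccc(OC)cc1 | intermediate (not isolated)
16 | (5S)-4-bromo-3-methylidene-5-[(1Z,3R,6Z)-3-[(tert-butyldimethylsilyl)oxy]-8-[(4-methoxyphenyl)methoxy]-2,6-dimethylocta-1,6-dien-1-yl]oxolan-2-one (both C4 epimers) | O=C1O[C@@H](/C=C(/C)[C@H](O[Si](C)(C)C(C)(C)C)CC/C(C)=C\COCc2ccc(OC)cc2)C(Br)C1=C | intermediate (not isolated)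
17 | (5S)-3-(bromomethyl)-5-[(1Z,3R,6Z)-3-[(tert-butyldimethylsilyl)oxy]-8-[(4-methoxyphenyl)methoxy]-2,6-dimethylocta-1,6-dien-1-yl]furan-2(5H)-one | O=C1O[C@@H](/C=C(/C)[C@H](O[Si](C)(C)C(C)(C)C)CC/C(C)=C\COCc2ccc(OC)cc2)C=C1CBr | intermediate
18 | (5S)-3-(bromomethyl)-5-[(1Z,3R,6Z)-3-[(tert-butyldimethylsilyl)oxy]-8-hydroxy-2,6-dimethylocta-1,6-dien-1-yl]furan-2(5H)-one | O=C1O[C@@H](/C=C(/C)[C@H](O[Si](C)(C)C(C)(C)C)CC/C(C)=C\CO)C=C1CBr | intermediate
19 | (2Z,6R,7Z)-8-[(2S)-4-(bromomethyl)-5-oxo-2,5-dihydrofuran-2-yl]-6-[(tert-butyldimethylsilyl)oxy]-3,7-dimethylocta-2,7-dienal | O=C1O[C@@H](/C=C(/C)[C@H](O[Si](C)(C)C(C)(C)C)CC/C(C)=C\C=O)C=C1CBr | intermediate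
20 | allylchromium from 19: dichloro{[(5S)-2-oxo-5-(side chain of 19)-2,5-dihydrofuran-3-yl]methyl}chromium | O=C1O[C@@H](/C=C(/C)[C@H](O[Si](C)(C)C(C)(C)C)CC/C(C)=C\C=O)C=C1C[Cr](Cl)Cl | intermediate (not isolated)
21 | (1R,4Z,6R,7S,8S,9Z)-1-[(tert-butyldimethylsilyl)oxy]-6-hydroxygermacra-4,9,11(13)-trien-12,8-olide | C=C1C(=O)O[C@H]2/C=C(/C)[C@H](O[Si](C)(C)C(C)(C)C)CC/C(C)=C\[C@@H](O)[C@H]12 | intermediate
22 | (1R,4R,5S,6S,7S,8S,9Z)-1-[(tert-butyldimethylsilyl)oxy]-4,5-epoxy-6-hydroxygermacra-9,11(13)-dien-12,8-olide | C=C1C(=O)O[C@H]2/C=C(/C)[C@H](O[Si](C)(C)C(C)(C)C)CC[C@@]3(C)O[C@H]3[C@@H](O)[C@H]12 | intermediate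
23 | angelic acid, (2Z)-2-methylbut-2-enoic acid | C/C=C(/C)C(=O)O | starting material
24 | (2Z)-2-methylbut-2-enoic 2,4,6-trichlorobenzoic anhydride | C/C=C(/C)C(=O)OC(=O)c1c(Cl)cc(Cl)cc1Cl | intermediate (not isolated)
25 | (1R,4R,5S,6S,7R,8S,9Z)-6-angeloyloxy-1-[(tert-butyldimethylsilyl)oxy]-4,5-epoxygermacra-9,11(13)-dien-12,8-olide | C=C1C(=O)O[C@H]2/C=C(/C)[C@H](O[Si](C)(C)C(C)(C)C)CC[C@@]3(C)O[C@H]3[C@@H](OC(=O)/C(C)=C\C)[C@H]12 | intermediate
26 | (1R,4R,5S,6S,7R,8S,9Z)-6-angeloyloxy-4,5-epoxy-1-hydroxygermacra-9,11(13)-dien-12,8-olide (CNP0191628.1) | C=C1C(=O)O[C@H]2/C=C(/C)[C@H](O)CC[C@@]3(C)O[C@H]3[C@@H](OC(=O)/C(C)=C\C)[C@H]12 | target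

## Step count and least certain steps

Total step count: 16 (steps 1–2 make the C7 reagent 3; steps 3–16 are the main line). Longest linear sequence: 14 steps, from nerol 4 to 26 (steps 3–16).

**Step 13 (key step).**
- Most likely failures are intermolecular coupling outrunning ring closure, premature protonation or 1,4-elimination (ring opening of the lactone) of the allylchromium before it reaches the aldehyde, and bond formation on the wrong face of C7 if the tether folds over the butenolide. Migration of the lactone to the new O6 alkoxide is a further possible loss.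
- The fallback replaces the short-lived, reductively generated organochromium by an isolable allylboron reagent whose cyclisation is homogeneous and triggered by a Lewis acid. It sets out from 18 and comes back at 21.
- Borylation of 18 with B2pin2 and Pd2(dba)3 (cat.) should give the primary pinacol allylboronate alcohol F1. MnO2 oxidation should give the boronate aldehyde F2. Sc(OTf)3 (cat.) in CH2Cl2 at high dilution should then close the ring by intramolecular allylboration through the same chair, with boron in place of chromium and the same locked allyl geometry. Aqueous work-up gives 21.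

**Step 10.**
- The chiral ligand may not impose enough facial control on the Z-enal. The substrate's own 1,4-bias should be small, because both C1 substituents point away from the carbonyl, but it may oppose the ligand.
- The new secondary allylic bromide may be reduced further, or the bromohydrin alkoxide may close to a vinyl epoxide instead of lactonising.
- The fallback builds the butenolide by carbonylation instead of allylation. It sets out from 13 and comes back at 17.
- Zinc–ProPhenol alkynylation of 13 with triethyl(prop-2-yn-1-yloxy)silane (an asymmetric alkynylation of an enal) should give the (4S)-propargylic alcohol F3.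
- Hydroxyl-directed trans-hydroalumination with NaAlH2(OCH2CH2OCH3)2 followed by iodine should give the (Z)-iodoalkenol F4.
- Carbonylative lactonisation with PdCl2(PPh3)2 (cat.), CO and Et3N should give the 3-[(triethylsilyloxy)methyl]butenolide F5.
- PPTS in methanol should remove the triethylsilyl group selectively to give the 3-(hydroxymethyl)butenolide F6, and CBr4/PPh3 converts F6 into 17.

**Step 14.**
- Facial selectivity may be poor if the ring does not adopt the conformation in which the vanadium alkoxide reaches C4=C5 from the O6 side. Oxidation of the allylic alcohol to the enone, or Lewis-acid-promoted lactone migration, may compete.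
- The fallback replaces substrate direction by catalyst control and changes the order of events. It sets out from 21 and comes back at 25.
- Compound 21 is first acylated with 23 under the conditions of step 15 to give the 6-O-angelate of 21, F7. The electron-rich C4=C5 alkene of F7 is then epoxidised with KHSO5 and a carbohydrate-derived chiral ketone (Shi epoxidation), the ketone antipode being chosen for the required face; this gives 25.

**Step 5.**
- An unbranched aliphatic aldehyde may give only moderate enantioselectivity, and aldol self-condensation may compete with alkynylation.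
- The fallback replaces asymmetric addition by asymmetric reduction. It sets out from 7 and comes back at 9.
- Addition of the lithium acetylide of 8 to 7 at −78 °C should give the racemic hydroxy ynoate F8. MnO2 oxidation should give the ynone F9. Midland reduction of F9 with the appropriate antipode of Alpine-Borane (B-isopinocampheyl-9-borabicyclo[3.3.1]nonane) should return 9.

## Further compounds

F1 | step 13 | (5S)-5-[(1Z,3R,6Z)-3-[(tert-butyldimethylsilyl)oxy]-8-hydroxy-2,6-dimethylocta-1,6-dien-1-yl]-3-[(4,4,5,5-tetramethyl-1,3,2-dioxaborolan-2-yl)methyl]furan-2(5H)-one | O=C1O[C@@H](/C=C(/C)[C@H](O[Si](C)(C)C(C)(C)C)CC/C(C)=C\CO)C=C1CB1OC(C)(C)C(C)(C)O1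
F2 | step 13 | (2Z,6R,7Z)-6-[(tert-butyldimethylsilyl)oxy]-3,7-dimethyl-8-{(2S)-5-oxo-4-[(4,4,5,5-tetramethyl-1,3,2-dioxaborolan-2-yl)methyl]-2,5-dihydrofuran-2-yl}octa-2,7-dienal | O=C1O[C@@H](/C=C(/C)[C@H](O[Si](C)(C)C(C)(C)C)CC/C(C)=C\C=O)C=C1CB1OC(C)(C)C(C)(C)O1
F3 | step 10 | (4S,5Z,7R,10Z)-7-[(tert-butyldimethylsilyl)oxy]-12-[(4-methoxyphenyl)methoxy]-6,10-dimethyl-1-[(triethylsilyl)oxy]dodeca-5,10-dien-2-yn-4-ol | CC[Si](CC)(CC)OCC#C[C@@H](O)/C=C(/C)[C@H](O[Si](C)(C)C(C)(C)C)CC/C(C)=C\COCc1ccc(OC)cc1
F4 | step 10 | (2Z,4S,5Z,7R,10Z)-7-[(tert-butyldimethylsilyl)oxy]-2-iodo-12-[(4-methoxyphenyl)methoxy]-6,10-dimethyl-1-[(triethylsilyl)oxy]dodeca-2,5,10-trien-4-ol | CC[Si](CC)(CC)OC/C(I)=C/[C@@H](O)/C=C(/C)[C@H](O[Si](C)(C)C(C)(C)C)CC/C(C)=C\COCc1ccc(OC)cc1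
F5 | step 10 | (5S)-5-[(1Z,3R,6Z)-3-[(tert-butyldimethylsilyl)oxy]-8-[(4-methoxyphenyl)methoxy]-2,6-dimethylocta-1,6-dien-1-yl]-3-{[(triethylsilyl)oxy]methyl}furan-2(5H)-one | O=C1O[C@@H](/C=C(/C)[C@H](O[Si](C)(C)C(C)(C)C)CC/C(C)=C\COCc2ccc(OC)cc2)C=C1CO[Si](CC)(CC)CC
F6 | step 10 | (5S)-5-[(1Z,3R,6Z)-3-[(tert-butyldimethylsilyl)oxy]-8-[(4-methoxyphenyl)methoxy]-2,6-dimethylocta-1,6-dien-1-yl]-3-(hydroxymethyl)furan-2(5H)-one | O=C1O[C@@H](/C=C(/C)[C@H](O[Si](C)(C)C(C)(C)C)CC/C(C)=C\COCc2ccc(OC)cc2)C=C1CO
F7 | step 14 | 6-O-angelate of 21: 6-angeloyloxy-1-[(tert-butyldimethylsilyl)oxy]germacra-4Z,9Z,11(13)-trien-12,8-olide with all stereocentres as in 21 | C=C1C(=O)O[C@H]2/C=C(/C)[C@H](O[Si](C)(C)C(C)(C)C)CC/C(C)=C\[C@@H](OC(=O)/C(C)=C\C)[C@H]12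
F8 | step 5 | racemic methyl (7Z)-4-hydroxy-9-[(4-methoxyphenyl)methoxy]-7-methylnon-7-en-2-ynoate | COC(=O)C#CC(O)CC/C(C)=C\COCc1ccc(OC)cc1
F9 | step 5 | methyl (7Z)-9-[(4-methoxyphenyl)methoxy]-7-methyl-4-oxonon-7-en-2-ynoate | COC(=O)C#CC(=O)CC/C(C)=C\COCc1ccc(OC)cc1
A1 | alternative 1 | acyclic metathesis precursor: 3-methylidene-5-vinyl-γ-butyrolactone carrying at C7 the (6S)-angeloyloxy, (4R,5S)-epoxy, (1R)-silyloxy chain that ends in a 2-propenyl group | C=C1C(=O)O[C@@H](C=C)[C@@H]1[C@H](OC(=O)/C(C)=C\C)[C@@H]1O[C@]1(C)CC[C@@H](O[Si](C)(C)C(C)(C)C)C(C)=C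
A2 | alternative 2 | methyl (2Z,4R,5Z,9R,10Z)-2-(bromomethyl)-9-[(tert-butyldimethylsilyl)oxy]-6,10-dimethyl-12-oxo-4-[(triethylsilyl)oxy]dodeca-2,5,10-trienoate | COC(=O)/C(CBr)=C/[C@H](O[Si](CC)(CC)CC)/C=C(/C)CC[C@@H](O[Si](C)(C)C(C)(C)C)/C(C)=C\C=O
A3 | alternative 3 | thirteen-membered diallyl ether: O bridging C8H2 and C13H2; ring Z-alkenes C9=C10 and C4=C5; C1 silyloxy (R); C6 triethylsilyloxy; C11 bearing CH2O-PMB | O1C/C=C(/C)[C@H](O[Si](C)(C)C(C)(C)C)CC/C(C)=C\[C@@H](O[Si](CC)(CC)CC)/C=C(\COCc2ccc(OC)cc2)C1
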